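**Retrosynthetic overview**
- The target comes from its tetra-MOM ether. The isopropenyl group on C2'' replaces a C2''–B bond by Zweifel olefination, with retention.
- The C8–C1'' bond is made in a single-flask enantioselective 1,2-diboration / site-selective Suzuki–Miyaura coupling of achiral 5-methylhexa-1,4-diene with the 8-iodoflavone.
- Enabling feature: C1''H2 (on C8 of ring A) and the adjacent stereocentre C2'' are the two carbons of a former terminal vinyl group. The third carbon substituent on C2'' is an sp2 carbon (isopropenyl) that a C–B bond can deliver stereospecifically. The C1''/C2'' pair therefore maps onto a vicinal bis(boronate) in which only the primary C–B bond cross-couples.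
- C8 is the ring-A CH between O7 and the pyranone O1, para to O5, and is more accessible than C6 (between two ethers). Per-etherified kaempferol is therefore iodinated there. The diene comes from allyl bromide and an isobutenyl Grignard reagent.
- No ring is formed in the route: rings A, C and B are taken intact from kaempferol.

Key step: step 4

Remark (assumption): C1'' is the CH2 on C8 and C2'' is the stereocentre; L* in step 4 is the antipode of the 3,5-diisopropylphenyl-TADDOL-derived phenylphosphonite that gives the (R)-configured bis(boronate), i.e. the sense that leads to (S)-1,2-diols from simple 1-alkenes after oxidation, and both antipodes are accessible from (R,R)- and (S,S)-tartrate.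

Step 1
Reactants: 1 kaempferol
Product: 2 3,5,7-tris(methoxymethoxy)-2-[4-(methoxymethoxy)phenyl]-4H-chromen-4-one
Conditions: NaH, MOMCl, DMF, 0 °C to rt, Ar
Reagents that add atoms: chloromethyl methyl ether (MOMCl), COCCl
Why: Fourfold Williamson-type O-alkylation in which NaH also deprotonates the chelated 5-OH, so that all four oxygens are capped as base-stable acetals that survive steps 2 to 5.

Step 2
Reactants: 2 kaempferol tetra-MOM ether
Product: 3 8-iodo-3,5,7-tris(methoxymethoxy)-2-[4-(methoxymethoxy)phenyl]-4H-chromen-4-one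
Conditions: NIS (1.05 equiv), DMF, rt, dark
Reagents that add atoms: N-iodosuccinimide, O=C1CCC(=O)N1I
Why: Electrophilic aromatic iodination under neutral conditions, where ring A is the most electron-rich ring and C8 (ortho to O7 and O1, para to O5) is less hindered than C6 between two OMOM groups, a selectivity well known for 5,7-dialkoxyflavones.

Step 3
Reactants: 4 allyl bromide; 5 2-methylprop-1-enylmagnesium bromide
Product: 6 5-methylhexa-1,4-diene
Conditions: CuI (5 mol %), THF, 0 °C to rt; distillation
Reagents that add atoms: none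
Why: Copper-catalysed allylic substitution with an alkenyl Grignard reagent, in which SN2 and SN2' attack on allyl bromide give the same skipped diene, so there is no regiochemical issue and no stereocentre is formed.

Step 4
Reactants: 6 5-methylhexa-1,4-diene; 3 8-iodo tetra-MOM kaempferol
Product: 8 8-[(2S)-5-methyl-2-(4,4,5,5-tetramethyl-1,3,2-dioxaborolan-2-yl)hex-4-en-1-yl]-3,5,7-tris(methoxymethoxy)-2-[4-(methoxymethoxy)phenyl]-4H-chromen-4-one, via vicinal bis(boronate) 7 (not isolated)
Conditions: 6 (1.4 equiv), B2pin2 (1.3 equiv), Pt(dba)3 (1 mol %), L* (1.2 mol %), THF, 60 °C; then 3 (1.0 equiv), Pd(OAc)2/RuPhos (2.5 mol %), KOH, THF/H2O 10:1, 70 °C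
Reagents that add atoms: bis(pinacolato)diboron, CC1(C)OB(OC1(C)C)B1OC(C)(C)C(C)(C)O1
Why: Pt(0) adds oxidatively to the B–B bond, the monosubstituted C1''=C2'' alkene of 6 inserts into a Pt–B bond and reductive elimination gives 7; after addition of 3, Pd(0)/RuPhos inserts into the C8–I bond, hydroxide binds to 7, the primary C1''–B bond transmetalates and reductive elimination forms C8–C1''. The closest known reaction type is the single-flask enantioselective diboration/Suzuki–Miyaura cascade of terminal alkenes with aryl halides. No ring is closed. The only new stereocentre, C2'', is fixed in the enantio-determining alkene insertion under control of the chiral phosphonite on Pt and is not touched in the coupling, because only the C1''–B bond reacts. The step needs alkene selectivity (the Pt catalyst accepts only the unhindered vinyl group and leaves the trisubstituted C=C alone), boron selectivity (the neighbouring secondary Bpin assists the hydroxide-bound primary boronate so that only the CH2–B bond transfers) and site selectivity on ring A (fixed by the iodine on C8). The bulky electron-rich RuPhos ligand should make reductive elimination at the doubly ortho-oxygenated C8 faster than beta-hydride elimination.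

Step 5
Reactants: 8 secondary boronate
Product: 11 8-[(2S)-5-methyl-2-(prop-1-en-2-yl)hex-4-en-1-yl]-3,5,7-tris(methoxymethoxy)-2-[4-(methoxymethoxy)phenyl]-4H-chromen-4-one, via lithium alkenylboronate complex 9 (not isolated), via beta-iodoalkyl boronate 10 (not isolated)
Conditions: 2-bromopropene, t-BuLi (1.95 equiv per bromide), Et2O, -78 °C; slow addition (1.1 equiv) to 8, THF, -78 °C; I2, THF, -78 °C; NaOMe, MeOH, -78 °C to rt
Reagents that add atoms: 2-bromopropene, C=C(C)Br; tert-butyllithium, [Li]C(C)(C)C (lithium of 9 only); iodine, II (iodine of 10 only)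
Why: Zweifel olefination, in which the alkenyllithium should be captured by the Lewis-acidic boron at -78 °C faster than by the vinylogous-ester C4 carbonyl (deactivated by O1, O5 and O7 and flanked by two OMOM groups), iodonium formation triggers a 1,2-metallate shift of C2'' with retention of configuration, and methoxide-induced anti-elimination of boron and iodide from 10 gives the 1,1-disubstituted alkene.

Step 6
Reactants: 11 tetra-MOM 8-lavandulylkaempferol
Product: 12 8-[(2S)-5-methyl-2-(prop-1-en-2-yl)hex-4-en-1-yl]-3,5,7-trihydroxy-2-(4-hydroxyphenyl)-4H-chromen-4-one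
Conditions: HCl (1.25 M in MeOH), THF, 40 °C
Reagents that add atoms: none
Why: Acid-catalysed transacetalisation of the four aryl MOM acetals to dimethoxymethane, standard for prenylated flavonoids, where dilute acid and mild temperature should leave both alkenes and the C2'' stereocentre untouched.

**Compound list**
1 | kaempferol | O=c1c(O)c(-c2ccc(O)cc2)oc2cc(O)cc(O)c12 | starting material
2 | 3,5,7-tris(methoxymethoxy)-2-[4-(methoxymethoxy)phenyl]-4H-chromen-4-one | COCOc1cc(OCOC)c2c(=O)c(OCOC)c(-c3ccc(OCOC)cc3)oc2c1 | intermediate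
3 | 8-iodo-3,5,7-tris(methoxymethoxy)-2-[4-(methoxymethoxy)phenyl]-4H-chromen-4-one | Ic1c(OCOC)cc(OCOC)c2c(=O)c(OCOC)c(-c3ccc(OCOC)cc3)oc12 | intermediate
4 | allyl bromide | C=CCBr | starting material
5 | 2-methylprop-1-enylmagnesium bromide | CC(C)=C[Mg]Br | starting material
6 | 5-methylhexa-1,4-diene | C=CCC=C(C)C | intermediate
7 | (R)-2,2'-(5-methylhex-4-ene-1,2-diyl)bis(4,4,5,5-tetramethyl-1,3,2-dioxaborolane) | CC1(C)OB(OC1(C)C)[C@@H](CC=C(C)C)CB1OC(C)(C)C(C)(C)O1 | intermediate
8 | 8-[(2S)-5-methyl-2-(4,4,5,5-tetramethyl-1,3,2-dioxaborolan-2-yl)hex-4-en-1-yl]-3,5,7-tris(methoxymethoxy)-2-[4-(methoxymethoxy)phenyl]-4H-chromen-4-one | CC1(C)OB(OC1(C)C)[C@@H](CC=C(C)C)Cc1c(OCOC)cc(OCOC)c2c(=O)c(OCOC)c(-c3ccc(OCOC)cc3)oc12 | intermediate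
9 | lithium isopropenyl(pinacolato)borate complex of 8, C2'' (S) | [Li+].C=C(C)[B-]1(OC(C)(C)C(C)(C)O1)[C@@H](CC=C(C)C)Cc1c(OCOC)cc(OCOC)c2c(=O)c(OCOC)c(-c3ccc(OCOC)cc3)oc12 | intermediate
10 | 8-[(2S)-2-[1-iodo-2-(4,4,5,5-tetramethyl-1,3,2-dioxaborolan-2-yl)propan-2-yl]-5-methylhex-4-en-1-yl] tetra-MOM flavone, both epimers at the boron-bearing carbon | ICC(C)(B1OC(C)(C)C(C)(C)O1)[C@@H](CC=C(C)C)Cc1c(OCOC)cc(OCOC)c2c(=O)c(OCOC)c(-c3ccc(OCOC)cc3)oc12 | intermediate
11 | 8-[(2S)-5-methyl-2-(prop-1-en-2-yl)hex-4-en-1-yl]-3,5,7-tris(methoxymethoxy)-2-[4-(methoxymethoxy)phenyl]-4H-chromen-4-one | C=C(C)[C@@H](CC=C(C)C)Cc1c(OCOC)cc(OCOC)c2c(=O)c(OCOC)c(-c3ccc(OCOC)cc3)oc12 | intermediate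
12 | 8-[(2S)-5-methyl-2-(prop-1-en-2-yl)hex-4-en-1-yl]-3,5,7-trihydroxy-2-(4-hydroxyphenyl)-4H-chromen-4-one (8-lavandulylkaempferol) | C=C(C)[C@@H](CC=C(C)C)Cc1c(O)cc(O)c2c(=O)c(O)c(-c3ccc(O)cc3)oc12 | target

Total step count: 6.
Longest linear sequence: 5 steps (1 to 2 to 3 to 8 to 11 to 12).

**Steps most likely to fail**

**Step 4.**
- Risk: oxidative addition and transmetalation at the doubly ortho-oxygenated C8 may be slow. Hydrodeiodination of the aryl iodide, protodeboronation of the bis(boronate) or hydroxide attack on the pyranone could then outrun the coupling.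
- Fallback, from 6 and 3, back at 8: the event is split into a less demanding sp2–sp2 coupling and a later borylation.
- Cross-metathesis of 6 with vinylboronic acid pinacol ester (second-generation ruthenium metathesis catalyst, CH2Cl2, 40 °C) should give 4,4,5,5-tetramethyl-2-[(1E)-5-methylhexa-1,4-dien-1-yl]-1,3,2-dioxaborolane F1.
- Suzuki–Miyaura coupling of it with 3 (Pd(dppf)Cl2, K3PO4, dioxane/H2O, 80 °C) should give the 8-[(1E)-5-methylhexa-1,4-dien-1-yl] tetra-MOM flavone F2, in which the same C8–C1'' bond is made.
- Copper-catalysed enantioselective protoboration of the aryl-conjugated alkene follows (CuCl, chiral NHC or bisphosphine of the appropriate antipode, NaOt-Bu, B2pin2, MeOH, THF). Copper goes to the benzylic C1'' and boron to C2'', which returns 8.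

**Step 5.**
- Risk: 1,2-addition of the alkenyllithium to the C4 carbonyl, or lithiation at C6, may compete with formation of the boron ate complex.
- Fallback, from 3, back at 11: no organolithium meets the flavone, because the complete side chain is brought in.
- Commercial (R)-(-)-lavandulol F3 is converted under Appel conditions (I2, PPh3, imidazole, CH2Cl2, 0 °C) into (R)-lavandulyl iodide F4.
- Zinc insertion (Zn dust, LiCl, THF, 25 to 40 °C) gives (R)-lavandulylzinc iodide F5.
- Negishi coupling with 3 (Pd2(dba)3/RuPhos, THF, 40 °C) leaves the beta-stereocentre untouched and gives 11.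

**Step 6.**
- Risk: protonation of the isopropenyl or prenyl alkene may be followed by addition of the liberated 7-OH (chroman formation) or by alkene migration.
- Fallback, from 11, back at 12: the acetals are exchanged for silyl ethers under buffered, non-protic conditions.
- TMSOTf and 2,2'-bipyridyl in MeCN at 0 °C should give the tetrakis(trimethylsilyl) ether of 8-lavandulylkaempferol F6.
- This ether is hydrolysed by water at neutral pH to 12.

**Further compounds**
F1 | step 4 | 4,4,5,5-tetramethyl-2-[(1E)-5-methylhexa-1,4-dien-1-yl]-1,3,2-dioxaborolane | CC(C)=CC/C=C/B1OC(C)(C)C(C)(C)O1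
F2 | step 4 | 8-[(1E)-5-methylhexa-1,4-dien-1-yl]-3,5,7-tris(methoxymethoxy)-2-[4-(methoxymethoxy)phenyl]-4H-chromen-4-one | CC(C)=CC/C=C/c1c(OCOC)cc(OCOC)c2c(=O)c(OCOC)c(-c3ccc(OCOC)cc3)oc12
F3 | step 5 | (R)-lavandulol, (2R)-5-methyl-2-(prop-1-en-2-yl)hex-4-en-1-ol | CC(C)=CC[C@@H](CO)C(C)=C
F4 | step 5 | (R)-lavandulyl iodide, (3R)-3-(iodomethyl)-2,6-dimethylhepta-1,5-diene | CC(C)=CC[C@@H](CI)C(C)=C
F5 | step 5 | (R)-lavandulylzinc iodide | CC(C)=CC[C@@H](C[Zn]I)C(C)=C
F6 | step 6 | 8-[(2S)-5-methyl-2-(prop-1-en-2-yl)hex-4-en-1-yl]-3,5,7-tris(trimethylsilyloxy)-2-[4-(trimethylsilyloxy)phenyl]-4H-chromen-4-one | C=C(C)[C@@H](CC=C(C)C)Cc1c(O[Si](C)(C)C)cc(O[Si](C)(C)C)c2c(=O)c(O[Si](C)(C)C)c(-c3ccc(O[Si](C)(C)C)cc3)oc12
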